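**Strategy.** With the chain numbered C1–C7 from the methoxycatechol ring, the syn-1,3-diol at C3/C5 between the two benzene rings is read as a reduced aldol. The C3–C4 bond is made by adding the methyl carbon of O-benzyl raspberry ketone (future C4, its carbonyl the future C5) to the formyl carbon (future C3) of a benzyl-protected cinnamaldehyde made from 5-hydroxyvanillin. A diisopinocampheylboron enolate sets C3. The six-membered boron aldolate chelate, reduced in the same flask with LiBH4, relays C3 to C5, so one operation joins the halves and sets both stereocentres. A single hydrogenation then saturates C1=C2 and frees the three phenols.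

Key step: step 4

Assumption: enol diisopinocampheylborinates of methyl ketones made from (+)-Ipc2BCl (from (−)-α-pinene) are taken to add to the si face of aldehydes; if the sense is the opposite, (−)-Ipc2BCl is used with no other change.

Step 1
Reactants: 1 3,4-dihydroxy-5-methoxybenzaldehyde (5-hydroxyvanillin)
Product: 2 3,4-bis(benzyloxy)-5-methoxybenzaldehyde
Conditions: BnBr, K2CO3, DMF, 60 °C
Reagents that add atoms: benzyl bromide, BrCc1ccccc1
Why: Williamson ether synthesis, in which both phenoxides are O-benzylated by SN2 on benzyl bromide while the aldehyde is inert, masking the acidic OH groups before the boron chemistry.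

Step 2
Reactants: 2 3,4-bis(benzyloxy)-5-methoxybenzaldehyde
Product: 3 (E)-3-[3,4-bis(benzyloxy)-5-methoxyphenyl]prop-2-enal
Conditions: Ph3P=CHCHO, toluene, 80 °C
Reagents that add atoms: (triphenylphosphoranylidene)acetaldehyde, O=CC=P(c1ccccc1)(c1ccccc1)c1ccccc1
Why: Wittig olefination with the stabilised formylmethylene ylide should give the (E)-enal, the ylide being kept near one equivalent to limit a second homologation.

Step 3
Reactants: 4 4-(4-hydroxyphenyl)butan-2-one (raspberry ketone)
Product: 5 4-[4-(benzyloxy)phenyl]butan-2-one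
Conditions: BnBr, K2CO3, acetone, reflux
Reagents that add atoms: benzyl bromide, BrCc1ccccc1
Why: Williamson ether synthesis, in which the phenol (far more acidic than the ketone α-hydrogens) is deprotonated by K2CO3 and O-benzylated, leaving the methyl ketone untouched.

Step 4
Reactants: 5 4-[4-(benzyloxy)phenyl]butan-2-one; 3 (E)-3-[3,4-bis(benzyloxy)-5-methoxyphenyl]prop-2-enal
Product: 8 (1E,3S,5S)-1-[3,4-bis(benzyloxy)-5-methoxyphenyl]-7-[4-(benzyloxy)phenyl]hept-1-ene-3,5-diol, via enol diisopinocampheylborinate 6 (not isolated), via boron aldolate 7 (not isolated)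
Conditions: (+)-Ipc2BCl, Et3N, Et2O, 0 °C; 3 (in CH2Cl2), −78 → −20 °C; LiBH4, −78 °C; then MeOH, pH 7 buffer, 30% H2O2, 0 °C → rt
Reagents that add atoms: none
Why: Ipc2BCl/Et3N enolises methyl ketone 5 on the CH3 side to enol borinate 6, which adds 1,2 to the formyl carbon of enal 3 through a closed six-membered boron-bridged transition state, forming the C3–C4 bond and the chelated aldolate 7; LiBH4 then reduces the boron-chelated C5 carbonyl in the same flask and buffered H2O2 frees the diol. The closest known reaction type is the diisopinocampheylboron-mediated methyl ketone aldol addition combined with in situ borohydride reduction of the boron aldolate (aldol–reduction to 1,3-syn diols), of which this is a direct application. No ring of the target is closed; the only ring involved is the transient six-membered B–O–C3–C4–C5=O chelate. C3 is set by the isopinocampheyl ligands on boron, which steer the enolate to the si face of the aldehyde (reagent control), and C5 is set by C3 through the chelate, external hydride adding to the face of the half-chair that leads to the 1,3-syn diol. The step needs regioselective enolisation, 1,2- over 1,4-addition, facial selectivity and syn reduction: the bulky chloroborane with a weak amine base deprotonates the unhindered methyl group, the cyclic transition state delivers the enolate carbon only to the carbonyl carbon, the enal cannot enolise or self-condense, and the benzyl ethers leave no acidic site that would consume the borane.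

Step 5
Reactants: 8 (1E,3S,5S)-1-[3,4-bis(benzyloxy)-5-methoxyphenyl]-7-[4-(benzyloxy)phenyl]hept-1-ene-3,5-diol
Product: 9 (3R,5S)-1-(3,4-dihydroxy-5-methoxyphenyl)-7-(4-hydroxyphenyl)heptane-3,5-diol
Conditions: H2 (1 atm), 10% Pd/C, degassed EtOAc–MeOH, rt
Reagents that add atoms: none
Why: Heterogeneous catalytic hydrogenation should saturate the styrenyl C1=C2 bond and hydrogenolyse the three benzyl aryl ethers in one operation without touching the two carbinol centres (the C3 descriptor changes from S to R only through the CIP priorities).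

**Compound list**

1 | 3,4-dihydroxy-5-methoxybenzaldehyde (5-hydroxyvanillin) | COc1cc(C=O)cc(O)c1O | starting material
2 | 3,4-bis(benzyloxy)-5-methoxybenzaldehyde | COc1cc(C=O)cc(OCc2ccccc2)c1OCc1ccccc1 | intermediate
3 | (E)-3-[3,4-bis(benzyloxy)-5-methoxyphenyl]prop-2-enal | COc1cc(/C=C/C=O)cc(OCc2ccccc2)c1OCc1ccccc1 | intermediate
4 | 4-(4-hydroxyphenyl)butan-2-one (raspberry ketone) | CC(=O)CCc1ccc(O)cc1 | starting material
5 | 4-[4-(benzyloxy)phenyl]butan-2-one | CC(=O)CCc1ccc(OCc2ccccc2)cc1 | intermediate
6 | enol diisopinocampheylborinate of 5, CH2=C(OBIpc2)CH2CH2C6H4OBn (Ipc = isopinocampheyl from (−)-α-pinene) | C=C(CCc1ccc(OCc2ccccc2)cc1)OB([C@H]1C[C@H]2C[C@@H]([C@@H]1C)C2(C)C)[C@H]1C[C@H]2C[C@@H]([C@@H]1C)C2(C)C | intermediate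
7 | boron aldolate: O-diisopinocampheylboryl derivative of (5S,6E)-7-[3,4-bis(benzyloxy)-5-methoxyphenyl]-1-[4-(benzyloxy)phenyl]-5-hydroxyhept-6-en-3-one | COc1cc(/C=C/[C@@H](OB([C@H]2C[C@H]3C[C@@H]([C@@H]2C)C3(C)C)[C@H]2C[C@H]3C[C@@H]([C@@H]2C)C3(C)C)CC(=O)CCc2ccc(OCc3ccccc3)cc2)cc(OCc2ccccc2)c1OCc1ccccc1 | intermediate
8 | (1E,3S,5S)-1-[3,4-bis(benzyloxy)-5-methoxyphenyl]-7-[4-(benzyloxy)phenyl]hept-1-ene-3,5-diol (syn diol) | COc1cc(/C=C/[C@@H](O)C[C@@H](O)CCc2ccc(OCc3ccccc3)cc2)cc(OCc2ccccc2)c1OCc1ccccc1 | intermediate
9 | (3R,5S)-1-(3,4-dihydroxy-5-methoxyphenyl)-7-(4-hydroxyphenyl)heptane-3,5-diol (syn diol) | COc1cc(CC[C@@H](O)C[C@@H](O)CCc2ccc(O)cc2)cc(O)c1O | target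

**Step count.** Total: 5 steps. Longest linear sequence: 4 steps (steps 1, 2, 4, 5).

**Steps most likely to fail**

Step 4. The isopinocampheyl ligands may discriminate the aldehyde faces only incompletely for an unsubstituted methyl ketone enolate, and 1,3-syn control erodes if the chelate opens before hydride delivery. Fallback, setting out from 5: kinetic silylation (LDA, TMSCl, THF, −78 °C) gives the trimethylsilyl enol ether of 5, F1. A Mukaiyama aldol addition of F1 to 3, catalysed by SiCl4 and a chiral bisphosphoramide Lewis base (CH2Cl2, −78 °C, catalyst enantiomer chosen for si-face addition), gives (5S,6E)-7-[3,4-bis(benzyloxy)-5-methoxyphenyl]-1-[4-(benzyloxy)phenyl]-5-hydroxyhept-6-en-3-one, F2. Narasaka–Prasad reduction of F2 (Et2BOMe, NaBH4, THF–MeOH, −78 °C) comes back to the route at 8.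

Step 5. Hydrogenolysis of the allylic (cinnamyl-type) C3–O bond, or palladium-mediated isomerisation of the allylic alcohol to a ketone, may compete with saturation of the alkene. Fallback, setting out from 8: metal-free diimide reduction (2-nitrobenzenesulfonylhydrazide, Et3N, CH2Cl2, rt) saturates C1=C2 first to give (3R,5S)-1-[3,4-bis(benzyloxy)-5-methoxyphenyl]-7-[4-(benzyloxy)phenyl]heptane-3,5-diol, F3. F3 no longer has an allylic C–O bond, and plain hydrogenolysis (H2, Pd(OH)2/C, EtOAc–MeOH) comes back to the route at 9.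

Step 2. The product enal may react again with the formyl ylide (over-homologation to the dienal), and the electron-rich aldehyde may convert sluggishly. Fallback, setting out from 2: Horner–Wadsworth–Emmons olefination (triethyl phosphonoacetate, NaH, THF, 0 °C → rt) gives ethyl (E)-3-[3,4-bis(benzyloxy)-5-methoxyphenyl]prop-2-enoate, F4. DIBAL-H reduction (CH2Cl2, −78 °C) gives (E)-3-[3,4-bis(benzyloxy)-5-methoxyphenyl]prop-2-en-1-ol, F5. Allylic oxidation of F5 with MnO2 (CH2Cl2, rt) comes back to the route at 3.

**Further compounds**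

F1 | step 4 | {[4-(4-(benzyloxy)phenyl)but-1-en-2-yl]oxy}trimethylsilane | C=C(CCc1ccc(OCc2ccccc2)cc1)O[Si](C)(C)C
F2 | step 4 | (5S,6E)-7-[3,4-bis(benzyloxy)-5-methoxyphenyl]-1-[4-(benzyloxy)phenyl]-5-hydroxyhept-6-en-3-one | COc1cc(/C=C/[C@@H](O)CC(=O)CCc2ccc(OCc3ccccc3)cc2)cc(OCc2ccccc2)c1OCc1ccccc1
F3 | step 5 | (3R,5S)-1-[3,4-bis(benzyloxy)-5-methoxyphenyl]-7-[4-(benzyloxy)phenyl]heptane-3,5-diol | COc1cc(CC[C@@H](O)C[C@@H](O)CCc2ccc(OCc3ccccc3)cc2)cc(OCc2ccccc2)c1OCc1ccccc1
F4 | step 2 | ethyl (E)-3-[3,4-bis(benzyloxy)-5-methoxyphenyl]prop-2-enoate | CCOC(=O)/C=C/c1cc(OC)c(OCc2ccccc2)c(OCc2ccccc2)c1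
F5 | step 2 | (E)-3-[3,4-bis(benzyloxy)-5-methoxyphenyl]prop-2-en-1-ol | COc1cc(/C=C/CO)cc(OCc2ccccc2)c1OCc1ccccc1
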